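The route rests on forming the C9–C11 bond (clerodane numbering) by an aliphatic Claisen rearrangement. It exploits the fact that the oxygen on C1 (ring A) and the side-chain carbon C11 on the quaternary C9 (ring B) sit 1,3 to each other across the ring-fusion carbon C10, on the same face. The precursor is a decalin with a C9=C10 alkene whose 1β-oxygen carries a 1-(furan-3-yl)vinyl group (a furoate ester after carbonyl methylenation). In one operation the rearrangement joins the furan side chain to the decalin, sets the C9 quaternary centre from the C1 carbinol and leaves a C1=C10 alkene, whose hydroboration later returns the 1β-oxygen and the trans ring fusion.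

Key step: step 11

Remarks
- Clerodane numbering is used for every bicyclic compound: decalin C1–C10, side chain C11–C16, C17 on C8, C18 on C4, C19 on C5, C20 on C9. The α face is that of C19 and C20; the β face is that of H-10 and C11.
- Assumption: the γ-hydroxylation in step 8 gives the axial 1α-alcohol, as peroxide oxidation of steroidal dienol ethers does. Should the 1β-alcohol form instead, step 9 would be run as a carbodiimide esterification with retention.
- The acetal carbon of 13–24 is drawn as a single epimer, assumed to be the one with the equatorial methyl group; it is removed in step 16 and its configuration has no consequence.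

Step 1
Reactants: 1 cyclohexane-1,3-dione; 2 allyl bromide
Product: 3 2-allylcyclohexane-1,3-dione
Conditions: KOH (aq. 20%), Cu powder (cat.), 0 °C → rt
Reagents that add atoms: none
Why: C-alkylation of the dione enolate, which in water should favour C- over O-allylation.

Step 2
Reactants: 3 2-allylcyclohexane-1,3-dione; 4 ethyl vinyl ketone
Product: 6 (S)-8a-allyl-5-methyl-3,4,8,8a-tetrahydronaphthalene-1,6(2H,7H)-dione, via triketone 5 (not isolated)
Conditions: Et3N (cat.), neat, rt; then D-phenylalanine (1 equiv), (1R)-(−)-10-camphorsulfonic acid (0.5 equiv), DMF, 30 → 70 °C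
Reagents that add atoms: none
Why: Robinson annulation (Michael addition, then Hajos–Parrish–Eder–Sauer–Wiechert aldol condensation) in which the D-amino-acid enamine should select one of the two enantiotopic ring carbonyls and so set the C5 quaternary centre in the sense opposite to that given by L-amino acids.

Step 3
Reactants: 6 allyl enone
Product: 7 C4 ethylene ketal of 6
Conditions: ethylene glycol, TsOH·H2O (cat.), 4 Å MS, CH2Cl2, rt
Reagents that add atoms: ethylene glycol, OCCO
Why: Acid-catalysed ketalisation, which should take the saturated C4 ketone much faster than the conjugated C8 ketone.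

Step 4
Reactants: 7 ketal enone
Product: 8 cross-conjugated 6,9(10)-dien-8-one
Conditions: IBX (2.5 equiv), DMSO/toluene, 75 °C
Reagents that add atoms: none
Why: IBX dehydrogenation through the enol at C7, the only α-methylene of the enone, should introduce the C6=C7 alkene.

Step 5
Reactants: 8 allyl dienone
Product: 9 (E)-prop-1-enyl dienone
Conditions: RuHCl(CO)(PPh3)3 (5 mol%), toluene, 80 °C
Reagents that add atoms: none
Why: Ruthenium-hydride alkene isomerisation (hydrometalation, β-hydride elimination) should move the terminal alkene to the internal position next to C5.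

Step 6
Reactants: 9 propenyl dienone
Product: 12 19-hydroxy dienone, via ozonide 10 (not isolated), via aldehyde 11 (not isolated)
Conditions: O3, CH2Cl2, −78 °C (stopped at first excess); Me2S; then NaBH4, EtOH/CH2Cl2, −78 °C
Reagents that add atoms: ozone, [O-][O+]=O
Why: Ozonolysis should cleave the electron-rich propenyl alkene in preference to the electron-poor dienone alkenes, and borohydride at low temperature should reduce only the aldehyde.

Step 7
Reactants: 12 19-hydroxy dienone
Product: 13 6α,19-O-ethylidene acetal enone
Conditions: MeCHO (5 equiv), Bi(NO3)3·5H2O (10 mol%), CH2Cl2, rt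
Reagents that add atoms: acetaldehyde, CC=O
Why: Hemiacetal formation on O-19 followed by intramolecular oxa-Michael addition to C6; the tether can reach C6 only on the C19 face, which sets 6α-O, and the acetal carbon should equilibrate to the equatorial-methyl epimer.

Step 8
Reactants: 13 acetal enone
Product: 15 1α-hydroxy enone, via silyl dienol ether 14 (not isolated)
Conditions: TBSOTf, Et3N, CH2Cl2, 0 °C → rt; then DMDO, acetone/CH2Cl2, −40 °C; aq. NaHCO3
Reagents that add atoms: dimethyldioxirane, CC1(C)OO1
Why: Vinylogous Rubottom oxidation: the linear (thermodynamic) dienol ether should be epoxidised at its terminal C1=C10 bond, with stereoelectronically controlled axial attack at C1 giving the 1α-alcohol.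

Step 9
Reactants: 15 1α-hydroxy enone; 16 furan-3-carboxylic acid
Product: 17 1β-(furan-3-carbonyloxy) enone
Conditions: PPh3, DIAD, THF, 0 °C → rt
Reagents that add atoms: none
Why: Mitsunobu esterification, whose SN2 inversion at the allylic axial carbinol should give the 1β-ester.

Step 10
Reactants: 17 furoate enone
Product: 18 1β-[1-(furan-3-yl)ethenyloxy]-8(17),9(10)-diene
Conditions: Cp2TiMe2 (5 equiv), toluene, 70 °C, dark; filtration through basic alumina
Reagents that add atoms: Cp2TiMe2 (dimethyltitanocene), [CH3-].[CH3-].[Ti+4].c1cc[cH-]c1.c1cc[cH-]c1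
Why: Petasis methylenation (Cp2Ti=CH2, oxatitanacyclobutane) should convert both the C8 ketone and the ester carbonyl into C=CH2 under non-basic conditions that spare the β-alkoxy ketone and both acetals.

Step 11
Reactants: 18 allyl vinyl ether
Product: 19 12-ketone with C9 quaternary centre, 1(10)-ene and 8(17)-methylene
Conditions: toluene, K2CO3 (trace), sealed tube, 150 °C
Reagents that add atoms: none
Why: A concerted suprafacial [3,3]-sigmatropic shift of the unit C11H2=C12(furyl)–O–C1–C10=C9 through a six-membered transition state breaks C1–O, forms C9–C11, turns C12 into the ketone and moves the alkene to C1=C10. The closest known reaction is the Claisen rearrangement of allyl 1-arylvinyl ethers made by ester methylenation. No ring is closed. The only new stereocentre, C9, is controlled by 1,3-chirality transfer from C1: the oxygen leaves the β face of C1 and C11 arrives on the β face of C9, giving C11 β and C20 α, and chair or boat geometry is irrelevant because C11 is CH2 and C12 becomes sp2. The step needs [3,3] shift to win over ionisation or elimination of the allylic ether. This should be secured by neutral, base-buffered conditions, by the axial C1–O bond (A(1,3) strain with C20 holds it aligned with the π system) and by the gain of a C=O bond.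

Step 12
Reactants: 19 Claisen ketone
Product: 20 8α-methyl ketone
Conditions: H2 (1 atm), RhCl(PPh3)3 (10 mol%), benzene, rt
Reagents that add atoms: none
Why: Homogeneous hydrogenation should reduce only the 1,1-disubstituted alkene, not the hindered C1=C10 alkene or the furan, adding H2 from the β face opposite the axial C20 methyl to give the equatorial 8α-methyl.

Step 13
Reactants: 20 furyl ketone
Product: 21 (12S)-alcohol
Conditions: (R)-2-methyl-CBS-oxazaborolidine (20 mol%), BH3·SMe2, THF, −30 °C; MeOH
Reagents that add atoms: none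
Why: Corey–Bakshi–Shibata reduction with the furyl ring as the large group; the (R)-catalyst should deliver hydride to give the 12S carbinol under reagent control.

Step 14
Reactants: 21 (12S)-alcohol
Product: 22 1β,12S-diol with 10β-H (trans-decalin)
Conditions: BH3·THF (excess), THF, 0 → 40 °C; then NaOH (aq.), H2O2, 0 °C → rt
Reagents that add atoms: hydrogen peroxide, OO
Why: Hydroboration–oxidation: anti-Markovnikov syn addition should come from the β face because the α face of C10 is shielded by the axial C19 and C20 groups, giving 10β-H and 1β-OH together.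

Step 15
Reactants: 22 diol; 23 (S)-2-methylbutanoic acid (two molecules per molecule of 22 enter the product; 3 equiv used)
Product: 24 1β,12-bis[(S)-2-methylbutanoate]
Conditions: 23 (3 equiv), EDC·HCl (3.5 equiv), DMAP (1 equiv), CH2Cl2, 0 °C → rt
Reagents that add atoms: (S)-2-methylbutanoic acid (second molecule of 23), CC[C@H](C)C(=O)O
Why: Steglich esterification of the 1β- and 12-hydroxyl groups, each of which takes up one molecule of 23, under mild conditions that should leave the α-stereocentre of the acid intact.

Step 16
Reactants: 24 bis-ester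
Product: 25 6α,19-dihydroxy-4-ketone
Conditions: HCl (aq. 2 M)/THF, 40 °C
Reagents that add atoms: water, O
Why: Acid-catalysed hydrolysis should remove both the dioxolane ketal and the ethylidene acetal, while the hindered α-branched esters survive.

Step 17
Reactants: 25 keto diol
Product: 26 18-chloro-4α,6α,19-triol
Conditions: ICH2Cl (6 equiv), MeLi·LiBr (5.5 equiv), THF, −78 °C; AcOH at −78 °C
Reagents that add atoms: chloroiodomethane, ClCI
Why: Chloromethyllithium, made by iodine–lithium exchange in the presence of the substrate, should add to the C4 ketone along the axial β trajectory, anti to the axial C19 on the neighbouring carbon, to give 4α-OH and β-CH2Cl; the cold acidic quench prevents epoxide closure.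

Step 18
Reactants: 26 chlorohydrin triol
Product: 27 6α,19-diacetate (furan analogue of the target)
Conditions: Ac2O (3 equiv), pyridine, DMAP (cat.), CH2Cl2, 0 °C → rt
Reagents that add atoms: acetic anhydride, CC(=O)OC(C)=O
Why: Acetylation of the primary and secondary alcohols; the hindered tertiary 4-OH should stay free.

Step 19
Reactants: 27 furan tetraester
Product: 29 ajugaciliatin A, via hydroxybutenolide 28 (not isolated)
Conditions: O2, hν, rose bengal (cat.), iPr2NEt, CH2Cl2/MeOH, −78 °C; then NaBH4, −20 °C; aq. HCl
Reagents that add atoms: dioxygen, O=O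
Why: Singlet oxygen [4+2] addition to the furan and base-directed Kornblum–DeLaMare fragmentation at the less hindered C15–H should give the 16-hydroxybutenolide, whose masked aldehyde is reduced and relactonised to the β-substituted butenolide.

Compound list
1 | cyclohexane-1,3-dione | O=C1CCCC(=O)C1 | starting material
2 | allyl bromide | C=CCBr | starting material
3 | 2-allylcyclohexane-1,3-dione | C=CCC1C(=O)CCCC1=O | intermediate
4 | ethyl vinyl ketone (pent-1-en-3-one) | CCC(=O)C=C | starting material
5 | 2-allyl-2-(3-oxopentyl)cyclohexane-1,3-dione | C=CCC1(CCC(=O)CC)C(=O)CCCC1=O | intermediate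
6 | (S)-8a-allyl-5-methyl-3,4,8,8a-tetrahydronaphthalene-1,6(2H,7H)-dione (5-allyl-9-methyl-9(10)-ene-4,8-dione) | C=CC[C@@]12CCC(=O)C(C)=C1CCCC2=O | intermediate
7 | 4,4-ethylenedioxy derivative of 6 (C4 ketone as 1,3-dioxolane, C8 enone free, same C5 configuration) | C=CC[C@@]12CCC(=O)C(C)=C1CCCC23OCCO3 | intermediate
8 | 5-allyl-4,4-ethylenedioxy-9-methyl-6,9(10)-dien-8-one (cross-conjugated dienone) | C=CC[C@@]12C=CC(=O)C(C)=C1CCCC23OCCO3 | intermediate
9 | dienone 8 with (E)-prop-1-enyl in place of allyl on C5 | C/C=C/[C@@]12C=CC(=O)C(C)=C1CCCC23OCCO3 | intermediate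
10 | secondary ozonide (1,2,4-trioxolane) of the propenyl group of 9 | CC1OOC(O1)[C@@]12C=CC(=O)C(C)=C1CCCC23OCCO3 | intermediate
11 | 5-formyl dienone (C19 aldehyde) | O=C[C@@]12C=CC(=O)C(C)=C1CCCC23OCCO3 | intermediate
12 | 5-(hydroxymethyl) dienone (19-hydroxy) | OC[C@@]12C=CC(=O)C(C)=C1CCCC23OCCO3 | intermediate
13 | 6α,19-O-ethylidene acetal of the 6α,19-dihydroxy-9(10)-en-8-one 4-ethylene ketal (acetal methyl equatorial, cis to H-6) | C[C@H]1OC[C@@]23[C@@H](O1)CC(=O)C(C)=C2CCCC34OCCO4 | intermediate
14 | 8-(tert-butyldimethylsilyloxy)-1(10),8-diene derived from 13 | C[C@H]1OC[C@@]23[C@@H](O1)CC(O[Si](C)(C)C(C)(C)C)=C(C)C2=CCCC34OCCO4 | intermediate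
15 | 1α-hydroxy derivative of 13 (axial OH, cis to C19) | C[C@H]1OC[C@@]23[C@@H](O1)CC(=O)C(C)=C2[C@@H](O)CCC34OCCO4 | intermediate
16 | furan-3-carboxylic acid | OC(=O)c1ccoc1 | starting material
17 | 1β-(furan-3-carbonyloxy) enone | C[C@H]1OC[C@@]23[C@@H](O1)CC(=O)C(C)=C2[C@H](OC(=O)c5ccoc5)CCC34OCCO4 | intermediate
18 | 1β-[1-(furan-3-yl)ethenyloxy]-8-methylene-9(10)-ene (acetal and ketal as in 13) | C[C@H]1OC[C@@]23[C@@H](O1)CC(=C)C(C)=C2[C@H](OC(=C)c5ccoc5)CCC34OCCO4 | intermediate
19 | 12-oxo-12-(furan-3-yl) compound with C9 quaternary (C20 α, C11 β), 1(10)-ene and 8(17)-methylene | O=C(c1ccoc1)C[C@@]1(C)C(=C)C[C@@H]2O[C@@H](C)OC[C@]23C1=CCCC34OCCO4 | intermediate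
20 | 8α-methyl (H-8β) 12-ketone, 1(10)-ene | O=C(c1ccoc1)C[C@@]1(C)[C@H](C)C[C@@H]2O[C@@H](C)OC[C@]23C1=CCCC34OCCO4 | intermediate
21 | (12S)-alcohol, 1(10)-ene | O[C@@H](C[C@@]1(C)[C@H](C)C[C@@H]2O[C@@H](C)OC[C@]23C1=CCCC34OCCO4)c1ccoc1 | intermediate
22 | 1β,12S-diol with 10β-H (trans-decalin) | O[C@@H](C[C@@]1(C)[C@H](C)C[C@@H]2O[C@@H](C)OC[C@]23[C@@H]1[C@H](O)CCC34OCCO4)c1ccoc1 | intermediate
23 | (S)-2-methylbutanoic acid | CC[C@H](C)C(=O)O | starting material
24 | 1β,12-bis[(S)-2-methylbutanoate] of 22 | CC[C@H](C)C(=O)O[C@@H](C[C@@]1(C)[C@H](C)C[C@@H]2O[C@@H](C)OC[C@]23[C@@H]1[C@H](OC(=O)[C@@H](C)CC)CCC34OCCO4)c1ccoc1 | intermediate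
25 | 6α,19-dihydroxy-4-ketone bis-ester | CC[C@H](C)C(=O)O[C@@H](C[C@@]1(C)[C@H](C)C[C@H](O)[C@]2(CO)[C@@H]1[C@H](OC(=O)[C@@H](C)CC)CCC2=O)c1ccoc1 | intermediate
26 | 18-chloro-4α,6α,19-triol bis-ester | CC[C@H](C)C(=O)O[C@@H](C[C@@]1(C)[C@H](C)C[C@H](O)[C@]2(CO)[C@@H]1[C@H](OC(=O)[C@@H](C)CC)CC[C@]2(O)CCl)c1ccoc1 | intermediate
27 | 6α,19-diacetate of 26 (furan-3-yl analogue of the target) | CC[C@H](C)C(=O)O[C@@H](C[C@@]1(C)[C@H](C)C[C@H](OC(C)=O)[C@]2(COC(C)=O)[C@@H]1[C@H](OC(=O)[C@@H](C)CC)CC[C@]2(O)CCl)c1ccoc1 | intermediate
28 | 16-hydroxybutenolide (5-hydroxy-4-substituted furan-2(5H)-one, C16 epimers) | CC[C@H](C)C(=O)O[C@@H](C[C@@]1(C)[C@H](C)C[C@H](OC(C)=O)[C@]2(COC(C)=O)[C@@H]1[C@H](OC(=O)[C@@H](C)CC)CC[C@]2(O)CCl)C1=CC(=O)OC1O | intermediate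
29 | ajugaciliatin A | CC[C@H](C)C(=O)O[C@@H](C[C@@]1(C)[C@H](C)C[C@H](OC(C)=O)[C@]2(COC(C)=O)[C@@H]1[C@H](OC(=O)[C@@H](C)CC)CC[C@]2(O)CCl)C1=CC(=O)OC1 | target

Total step count: 19. Longest linear sequence: 19 steps (1 → 29); compounds 2, 4, 16 and 23 are purchased.

Steps most likely to fail

Step 7. The hemiacetal may not add to the neopentyl β-carbon C6 because the conjugate addition is reversible, or the 4-(hydroxymethyl)dienone may lose formaldehyde and aromatise under the Lewis acid. The fallback sets out from 12 and returns at 13, and delivers the oxygen through boron instead of through a hemiacetal. Phenylboronic acid with 4 Å MS and catalytic diisopropylamine in toluene should convert 12 into its O-19 boronic hemiester, whose amine-activated B–OH adds intramolecularly to C6 (boronate-tethered oxa-Michael addition) to give the cyclic phenylboronate F1. Transesterification with pinacol in THF should free the 6α,19-dihydroxy enone F2, and acetaldehyde dimethyl acetal with PPTS in CH2Cl2 should then give 13.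

Step 11. The doubly allylic, acid-sensitive enol ether may ionise at C1 and eliminate, or hydrolyse, before the congested transition state is reached. The fallback sets out from 17 and returns at 19; it makes the same bond by an Eschenmoser–Claisen rearrangement and attaches the furan afterwards. K2CO3 in MeOH at 0 °C should cleave the furoate to the 1β-hydroxy enone F3. Cp2TiMe2 in toluene at 70 °C should methylenate the C8 ketone to give the 1β-hydroxy diene F4. N,N-Dimethylacetamide dimethyl acetal in xylene at 140 °C should give, by the same suprafacial transfer from O-1 to C9, the N,N-dimethylamide F5. Furan-3-yllithium (from 3-bromofuran and n-BuLi, THF, −78 °C) should add once to the tertiary amide and give ketone 19 on work-up.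

Step 17. The carbenoid may attack the ester carbonyls, the lithium β-alkoxides of the keto diol may undergo retro-aldol cleavage, or the chloro alkoxide may close to the epoxide on warming. The fallback sets out from 25 and returns at 27; it introduces chlorine by opening an epoxide instead of adding a chlorinated carbanion. Ac2O, pyridine and DMAP should give the keto diacetate F6. Dimethylsulfonium methylide (Me3S+ I−, KN(SiMe3)2, THF, −10 °C; Corey–Chaykovsky reaction, axial attack from the β face) should give the 4α,18-epoxide F7. LiCl and AcOH in THF at rt should open it at the primary C18 to give 27.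

Further compounds
F1 | step 7 | cyclic phenylboronate of the 6α,19-dihydroxy-9(10)-en-8-one 4-ethylene ketal | c1ccccc1B1OC[C@@]23[C@@H](O1)CC(=O)C(C)=C2CCCC34OCCO4
F2 | step 7 | 6α,19-dihydroxy-9(10)-en-8-one 4-ethylene ketal | OC[C@@]12[C@@H](O)CC(=O)C(C)=C1CCCC23OCCO3
F3 | step 11 | 1β-hydroxy enone (C1 epimer of 15) | C[C@H]1OC[C@@]23[C@@H](O1)CC(=O)C(C)=C2[C@H](O)CCC34OCCO4
F4 | step 11 | 1β-hydroxy-8-methylene-9(10)-ene | C[C@H]1OC[C@@]23[C@@H](O1)CC(=C)C(C)=C2[C@H](O)CCC34OCCO4
F5 | step 11 | N,N-dimethylamide of the C12 acid (C9 quaternary, 1(10)-ene, 8(17)-methylene) | CN(C)C(=O)C[C@@]1(C)C(=C)C[C@@H]2O[C@@H](C)OC[C@]23C1=CCCC34OCCO4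
F6 | step 17 | 6α,19-diacetoxy-4-ketone bis-ester | CC[C@H](C)C(=O)O[C@@H](C[C@@]1(C)[C@H](C)C[C@H](OC(C)=O)[C@]2(COC(C)=O)[C@@H]1[C@H](OC(=O)[C@@H](C)CC)CCC2=O)c1ccoc1
F7 | step 17 | 4α,18-epoxide tetraester | CC[C@H](C)C(=O)O[C@@H](C[C@@]1(C)[C@H](C)C[C@H](OC(C)=O)[C@]2(COC(C)=O)[C@@H]1[C@H](OC(=O)[C@@H](C)CC)CC[C@]23CO3)c1ccoc1
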